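**Retrosynthetic overview**
- Target ⇐ 6‑O‑veratroylation, hydroxyl‑directed epoxidation of the C8=C9 alkene and C2 acetylation of a trans‑fused hydroazulene diol.
- Five‑membered ring ⇐ intramolecular aldol of a cycloheptene 1,4‑diketone (acetyl on C1, isobutyryl on C5), then hydroxyl‑directed anti reduction at C2.
- Seven‑membered ring ⇐ ring‑closing metathesis (allyl + methallyl); acetyl ⇐ Wacker oxidation of the C1 vinyl group; isobutyryl ⇐ the carboxylic acid.
- C1–C5 bond (quaternary C1, tertiary C5) ⇐ chelated dianionic ester‑enolate Claisen [3,3] rearrangement of an (E)‑3‑methylhexa‑2,5‑dienyl β‑hydroxy ester.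
- β‑Hydroxy ester ⇐ ethyl (R)‑4‑chloro‑3‑hydroxybutanoate, the only source of chirality. Ring order: seven‑membered ring, then five‑membered ring, then epoxide.

Assumption: daucane atom labels are used in the explanations (C‑1 angular‑methyl carbon, C‑2 acetoxy carbon, C‑4 isopropyl carbinol, C‑5 ring‑fusion CH, C‑6 ester carbon, C‑8/C‑9 epoxide); the target is (1R,2S,4R,5S,6S,8R,9S) in these labels, and ethyl (R)‑4‑chloro‑3‑hydroxybutanoate is taken as a cheap bulk chiral building block.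

**Step 1**
Reactants: 1 ethyl (3R)-4-chloro-3-hydroxybutanoate
Product: 2 ethyl 2-[(2R)-oxiran-2-yl]acetate
Conditions: Ag2O (1.1 equiv), DME, 80 °C
Reagents that add atoms: none
Why: Silver‑assisted intramolecular Williamson closure (halohydrin to epoxide) under non‑basic conditions avoids β‑elimination, and the carbinol stereocentre is not touched.

**Step 2**
Reactants: 2 ethyl 2-[(2R)-oxiran-2-yl]acetate; 3 isopropenylmagnesium bromide
Product: 4 ethyl (3S)-3-hydroxy-5-methylhex-5-enoate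
Conditions: CuI (10 mol %), THF, −40 to −20 °C; cold 1 M HCl work‑up
Reagents that add atoms: none
Why: Copper‑catalysed Grignard opening of the terminal epoxide at the CH2 carbon (SN2) installs the methallyl unit (C‑7/C‑8) and leaves the C‑6 carbinol centre untouched (the descriptor changes only through priorities).

**Step 3**
Reactants: 5 pent-1-en-4-yne
Product: 7 (2E)-3-methylhexa-2,5-dien-1-ol, via alkenylalane 6 (not isolated)
Conditions: AlMe3 (2 equiv), Cp2ZrCl2 (20 mol %), CH2Cl2, 0 °C to rt; then (CH2O)n, THF, 0 °C to rt; 1 M HCl work‑up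
Reagents that add atoms: trimethylaluminium, C[Al](C)C; formaldehyde (as paraformaldehyde), C=O
Why: Negishi zirconium‑catalysed syn‑carboalumination of the terminal alkyne puts Me and Al cis, and hydroxymethylation of the C–Al bond with retention gives the (E)‑allylic alcohol.

**Step 4**
Reactants: 4 ethyl (3S)-3-hydroxy-5-methylhex-5-enoate; 7 (2E)-3-methylhexa-2,5-dien-1-ol
Product: 8 (2E)-3-methylhexa-2,5-dien-1-yl (3S)-3-hydroxy-5-methylhex-5-enoate
Conditions: Ti(OEt)4 (10 mol %), toluene, 100 °C, removal of EtOH (4 Å sieves)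
Reagents that add atoms: none
Why: Titanate‑catalysed transesterification driven by removal of ethanol tolerates the free β‑hydroxyl and the alkenes.

**Step 5**
Reactants: 8 (2E)-3-methylhexa-2,5-dien-1-yl (3S)-3-hydroxy-5-methylhex-5-enoate
Product: 10 (2S,3S)-3-hydroxy-5-methyl-2-[(3S)-3-methylhexa-1,5-dien-3-yl]hex-5-enoic acid, via chelated dilithium dianion 9 (not isolated)
Conditions: LiN(iPr)2 (2.3 equiv), THF, −78 °C; warm to 50 °C; 1 M HCl work‑up
Reagents that add atoms: none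
Why: Dianionic ester‑enolate (Ireland‑type) Claisen [3,3]-sigmatropic rearrangement through a chair transition state: the lithium chelate fixes the enolate geometry and blocks one face so the new C‑5 centre forms anti to the C‑6 hydroxyl, and the (E)‑alkene (methyl axial, allyl equatorial) then sets the quaternary C‑1 centre.

**Step 6**
Reactants: 10 (2S,3S)-3-hydroxy-5-methyl-2-[(3S)-3-methylhexa-1,5-dien-3-yl]hex-5-enoic acid
Product: 12 (2S,3S)-3-[(tert-butyldimethylsilyl)oxy]-5-methyl-2-[(3S)-3-methylhexa-1,5-dien-3-yl]hex-5-enoic acid, via bis-silylated ester 11 (not isolated)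
Conditions: TBSOTf (2.5 equiv), 2,6‑lutidine, CH2Cl2, 0 °C; then K2CO3, MeOH/H2O, rt; work‑up at pH 4
Reagents that add atoms: tert-butyldimethylsilyl trifluoromethanesulfonate, CC(C)(C)[Si](C)(C)OS(=O)(=O)C(F)(F)F
Why: Exhaustive silylation followed by selective hydrolysis of the labile silyl ester protects the C‑6 hydroxyl for the organometallic and base steps.

**Step 7**
Reactants: 12 (2S,3S)-3-[(tert-butyldimethylsilyl)oxy]-5-methyl-2-[(3S)-3-methylhexa-1,5-dien-3-yl]hex-5-enoic acid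
Product: 13 (1S,2S,7S)-7-[(tert-butyldimethylsilyl)oxy]-2-ethenyl-2,5-dimethylcyclohept-4-ene-1-carboxylic acid
Conditions: second‑generation Grubbs catalyst RuCl2(=CHPh)(PCy3)(H2IMes) (5 mol %), CH2Cl2 (0.005 M), 40 °C
Reagents that add atoms: none
Why: Ring‑closing metathesis of the allyl and methallyl groups gives the trisubstituted cycloheptene (C‑8=C‑9) with loss of ethene; the vinyl group on the quaternary carbon is too hindered to initiate and can only form a cyclobutene with the allyl carbene.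

**Step 8**
Reactants: 13 (1S,2S,7S)-7-[(tert-butyldimethylsilyl)oxy]-2-ethenyl-2,5-dimethylcyclohept-4-ene-1-carboxylic acid; 14 isopropylmagnesium chloride
Product: 16 1-[(1S,2S,7S)-7-[(tert-butyldimethylsilyl)oxy]-2-ethenyl-2,5-dimethylcyclohept-4-en-1-yl]-2-methylpropan-1-one, via acid chloride 15 (not isolated)
Conditions: 1‑chloro‑N,N,2‑trimethylprop‑1‑en‑1‑amine (1.2 equiv), CH2Cl2, 0 °C to rt; then 14 (1.1 equiv), Fe(acac)3 (3 mol %), THF, −78 °C
Reagents that add atoms: none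
Why: Neutral acid‑chloride formation and iron‑catalysed acylation of the Grignard reagent stop at the ketone and do not epimerise C‑5.

**Step 9**
Reactants: 16 1-[(1S,2S,7S)-7-[(tert-butyldimethylsilyl)oxy]-2-ethenyl-2,5-dimethylcyclohept-4-en-1-yl]-2-methylpropan-1-one
Product: 17 1-[(1S,2R,7S)-2-acetyl-7-[(tert-butyldimethylsilyl)oxy]-2,5-dimethylcyclohept-4-en-1-yl]-2-methylpropan-1-one
Conditions: PdCl2 (10 mol %), CuCl (1 equiv), O2 (1 atm), DMF/H2O 7:1, rt
Reagents that add atoms: water, O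
Why: Tsuji–Wacker oxidation turns the terminal vinyl group of this γ,δ‑unsaturated ketone into the methyl ketone (Markovnikov), while the trisubstituted ring alkene is inert.

**Step 10**
Reactants: 17 1-[(1S,2R,7S)-2-acetyl-7-[(tert-butyldimethylsilyl)oxy]-2,5-dimethylcyclohept-4-en-1-yl]-2-methylpropan-1-one
Product: 18 (3R,3aS,4S,8aR)-4-[(tert-butyldimethylsilyl)oxy]-3-hydroxy-6,8a-dimethyl-3-(propan-2-yl)-3,3a,4,5,8,8a-hexahydroazulen-1(2H)-one
Conditions: LiN(iPr)2 (1.05 equiv), THF, −78 °C; AcOH quench at −78 °C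
Reagents that add atoms: none
Why: Kinetic deprotonation at the acetyl CH3 and 5‑exo intramolecular aldol addition to the isopropyl ketone close the cyclopentanone; the isopropyl group takes the face cis to H‑5, away from C‑6–OTBS and the angular methyl, so the new C‑4 hydroxyl is cis to the angular methyl.

**Step 11**
Reactants: 18 (3R,3aS,4S,8aR)-4-[(tert-butyldimethylsilyl)oxy]-3-hydroxy-6,8a-dimethyl-3-(propan-2-yl)-3,3a,4,5,8,8a-hexahydroazulen-1(2H)-one
Product: 19 (1S,3R,3aS,4S,8aR)-4-[(tert-butyldimethylsilyl)oxy]-6,8a-dimethyl-3-(propan-2-yl)-1,2,3,3a,4,5,8,8a-octahydroazulene-1,3-diol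
Conditions: Me4NBH(OAc)3 (6 equiv), MeCN/AcOH 1:1, −30 to 0 °C
Reagents that add atoms: none
Why: Evans–Saksena reduction: the C‑4 hydroxyl binds the triacetoxyborohydride and delivers hydride to its own face, giving the 1,3‑anti diol with C‑2–OH trans to the angular methyl.

**Step 12**
Reactants: 19 (1S,3R,3aS,4S,8aR)-4-[(tert-butyldimethylsilyl)oxy]-6,8a-dimethyl-3-(propan-2-yl)-1,2,3,3a,4,5,8,8a-octahydroazulene-1,3-diol
Product: 20 (1S,3R,3aS,4S,8aR)-4-[(tert-butyldimethylsilyl)oxy]-3-hydroxy-6,8a-dimethyl-3-(propan-2-yl)-1,2,3,3a,4,5,8,8a-octahydroazulen-1-yl acetate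
Conditions: Ac2O (3 equiv), pyridine, DMAP (10 mol %), CH2Cl2, rt
Reagents that add atoms: acetic anhydride, CC(=O)OC(C)=O
Why: DMAP‑catalysed acylation takes the secondary C‑2 hydroxyl and leaves the hindered tertiary C‑4 hydroxyl free.

**Step 13**
Reactants: 20 (1S,3R,3aS,4S,8aR)-4-[(tert-butyldimethylsilyl)oxy]-3-hydroxy-6,8a-dimethyl-3-(propan-2-yl)-1,2,3,3a,4,5,8,8a-octahydroazulen-1-yl acetate
Product: 21 (1S,3R,3aS,4S,8aR)-3,4-dihydroxy-6,8a-dimethyl-3-(propan-2-yl)-1,2,3,3a,4,5,8,8a-octahydroazulen-1-yl acetate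
Conditions: HF·pyridine, THF/pyridine, 0 °C to rt
Reagents that add atoms: none
Why: Fluoride‑mediated desilylation under buffered conditions leaves the acetate, the tertiary alcohol and the alkene intact.

**Step 14**
Reactants: 21 (1S,3R,3aS,4S,8aR)-3,4-dihydroxy-6,8a-dimethyl-3-(propan-2-yl)-1,2,3,3a,4,5,8,8a-octahydroazulen-1-yl acetate
Product: 22 (1S,3R,3aS,4S,6R,7S,8aR)-6,7-epoxy-3,4-dihydroxy-6,8a-dimethyl-3-(propan-2-yl)decahydroazulen-1-yl acetate
Conditions: VO(acac)2 (5 mol %), tBuOOH (1.5 equiv, decane solution), CH2Cl2, 0 °C to rt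
Reagents that add atoms: tert-butyl hydroperoxide, CC(C)(C)OO
Why: Vanadium‑catalysed hydroxyl‑directed epoxidation: the homoallylic C‑6 hydroxyl delivers oxygen to its own face of the C‑8=C‑9 alkene, which is also the face away from the angular methyl.

**Step 15**
Reactants: 22 (1S,3R,3aS,4S,6R,7S,8aR)-6,7-epoxy-3,4-dihydroxy-6,8a-dimethyl-3-(propan-2-yl)decahydroazulen-1-yl acetate; 23 3,4-dimethoxybenzoyl chloride
Product: 24 (1S,3R,3aS,4S,6R,7S,8aR)-1-(acetyloxy)-6,7-epoxy-3-hydroxy-6,8a-dimethyl-3-(propan-2-yl)decahydroazulen-4-yl 3,4-dimethoxybenzoate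
Conditions: Et3N (3 equiv), DMAP (1 equiv), CH2Cl2, 0 to 40 °C
Reagents that add atoms: none
Why: DMAP‑catalysed esterification of the only secondary hydroxyl; the tertiary alcohol and the epoxide do not react.

**Compound list**
1 | ethyl (3R)-4-chloro-3-hydroxybutanoate | CCOC(=O)C[C@@H](O)CCl | starting material
2 | ethyl 2-[(2R)-oxiran-2-yl]acetate | CCOC(=O)C[C@@H]1CO1 | intermediate
3 | isopropenylmagnesium bromide | CC(=C)[Mg]Br | starting material
4 | ethyl (3S)-3-hydroxy-5-methylhex-5-enoate | CCOC(=O)C[C@@H](O)CC(C)=C | intermediate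
5 | pent-1-en-4-yne | C=CCC#C | starting material
6 | dimethyl[(1E)-2-methylpenta-1,4-dien-1-yl]alumane | C=CC/C(C)=C/[Al](C)C | intermediate (not isolated)
7 | (2E)-3-methylhexa-2,5-dien-1-ol | C=CC/C(C)=C/CO | intermediate
8 | (2E)-3-methylhexa-2,5-dien-1-yl (3S)-3-hydroxy-5-methylhex-5-enoate | C=CC/C(C)=C/COC(=O)C[C@@H](O)CC(C)=C | intermediate
9 | dilithium (1E,3S)-5-methyl-1-{[(2E)-3-methylhexa-2,5-dien-1-yl]oxy}hexa-1,5-diene-1,3-bis(olate) (OLi cis to C-3) | C=CC/C(C)=C/CO/C(O[Li])=C/[C@@H](O[Li])CC(C)=C | intermediate (not isolated)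
10 | (2S,3S)-3-hydroxy-5-methyl-2-[(3S)-3-methylhexa-1,5-dien-3-yl]hex-5-enoic acid | OC(=O)[C@H]([C@@H](O)CC(C)=C)[C@](C)(C=C)CC=C | intermediate
11 | tert-butyldimethylsilyl (2S,3S)-3-[(tert-butyldimethylsilyl)oxy]-5-methyl-2-[(3S)-3-methylhexa-1,5-dien-3-yl]hex-5-enoate | CC(C)(C)[Si](C)(C)OC(=O)[C@H]([C@@H](O[Si](C)(C)C(C)(C)C)CC(C)=C)[C@](C)(C=C)CC=C | intermediate (not isolated)
12 | (2S,3S)-3-[(tert-butyldimethylsilyl)oxy]-5-methyl-2-[(3S)-3-methylhexa-1,5-dien-3-yl]hex-5-enoic acid | OC(=O)[C@H]([C@@H](O[Si](C)(C)C(C)(C)C)CC(C)=C)[C@](C)(C=C)CC=C | intermediate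
13 | (1S,2S,7S)-7-[(tert-butyldimethylsilyl)oxy]-2-ethenyl-2,5-dimethylcyclohept-4-ene-1-carboxylic acid | OC(=O)[C@@H]1[C@@H](O[Si](C)(C)C(C)(C)C)CC(C)=CC[C@@]1(C)C=C | intermediate
14 | isopropylmagnesium chloride | CC(C)[Mg]Cl | starting material
15 | (1S,2S,7S)-7-[(tert-butyldimethylsilyl)oxy]-2-ethenyl-2,5-dimethylcyclohept-4-ene-1-carbonyl chloride | ClC(=O)[C@@H]1[C@@H](O[Si](C)(C)C(C)(C)C)CC(C)=CC[C@@]1(C)C=C | intermediate (not isolated)
16 | 1-[(1S,2S,7S)-7-[(tert-butyldimethylsilyl)oxy]-2-ethenyl-2,5-dimethylcyclohept-4-en-1-yl]-2-methylpropan-1-one | CC(C)C(=O)[C@@H]1[C@@H](O[Si](C)(C)C(C)(C)C)CC(C)=CC[C@@]1(C)C=C | intermediate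
17 | 1-[(1S,2R,7S)-2-acetyl-7-[(tert-butyldimethylsilyl)oxy]-2,5-dimethylcyclohept-4-en-1-yl]-2-methylpropan-1-one | CC(C)C(=O)[C@@H]1[C@@H](O[Si](C)(C)C(C)(C)C)CC(C)=CC[C@@]1(C)C(C)=O | intermediate
18 | (3R,3aS,4S,8aR)-4-[(tert-butyldimethylsilyl)oxy]-3-hydroxy-6,8a-dimethyl-3-(propan-2-yl)-3,3a,4,5,8,8a-hexahydroazulen-1(2H)-one | CC(C)(C)[Si](C)(C)O[C@H]1CC(C)=CC[C@@]2(C)C(=O)C[C@@](O)(C(C)C)[C@H]12 | intermediate
19 | (1S,3R,3aS,4S,8aR)-4-[(tert-butyldimethylsilyl)oxy]-6,8a-dimethyl-3-(propan-2-yl)-1,2,3,3a,4,5,8,8a-octahydroazulene-1,3-diol | CC(C)(C)[Si](C)(C)O[C@H]1CC(C)=CC[C@@]2(C)[C@@H](O)C[C@@](O)(C(C)C)[C@H]12 | intermediate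
20 | (1S,3R,3aS,4S,8aR)-4-[(tert-butyldimethylsilyl)oxy]-3-hydroxy-6,8a-dimethyl-3-(propan-2-yl)-1,2,3,3a,4,5,8,8a-octahydroazulen-1-yl acetate | CC(C)(C)[Si](C)(C)O[C@H]1CC(C)=CC[C@@]2(C)[C@@H](OC(C)=O)C[C@@](O)(C(C)C)[C@H]12 | intermediate
21 | (1S,3R,3aS,4S,8aR)-3,4-dihydroxy-6,8a-dimethyl-3-(propan-2-yl)-1,2,3,3a,4,5,8,8a-octahydroazulen-1-yl acetate | O[C@H]1CC(C)=CC[C@@]2(C)[C@@H](OC(C)=O)C[C@@](O)(C(C)C)[C@H]12 | intermediate
22 | (1S,3R,3aS,4S,6R,7S,8aR)-6,7-epoxy-3,4-dihydroxy-6,8a-dimethyl-3-(propan-2-yl)decahydroazulen-1-yl acetate | O[C@H]1C[C@@]2(C)O[C@H]2C[C@@]2(C)[C@@H](OC(C)=O)C[C@@](O)(C(C)C)[C@H]12 | intermediate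
23 | 3,4-dimethoxybenzoyl chloride | COc1ccc(C(Cl)=O)cc1OC | starting material
24 | (1S,3R,3aS,4S,6R,7S,8aR)-1-(acetyloxy)-6,7-epoxy-3-hydroxy-6,8a-dimethyl-3-(propan-2-yl)decahydroazulen-4-yl 3,4-dimethoxybenzoate | COc1ccc(C(=O)O[C@H]2C[C@@]3(C)O[C@H]3C[C@@]3(C)[C@@H](OC(C)=O)C[C@@](O)(C(C)C)[C@H]23)cc1OC | target

**Totals and risks**
Total step count: 15. Longest linear sequence: 14 steps (1 to 24 through steps 1, 2 and 4–15; step 3 is the side branch).

Most likely to fail, step 5 (Claisen rearrangement). The lithium dianion may rearrange sluggishly at the fully substituted alkene terminus or lose selectivity. Fallback, from 8 back to 12: silylate first (TBSCl, imidazole, DMF) to (2E)-3-methylhexa-2,5-dien-1-yl (3S)-3-[(tert-butyldimethylsilyl)oxy]-5-methylhex-5-enoate F1. Enolise with LiN(iPr)2 in THF/DMPU at −78 °C and trap with Me3SiCl to give the (Z)-trimethylsilyl ketene acetal F2. Warm to 60 °C so the neutral ketene acetal undergoes the Ireland–Claisen shift to the trimethylsilyl ester of 12 F3, and hydrolyse with dilute acid to reach 12. Control then rests on enolate geometry and allylic strain at the silyloxy centre instead of lithium chelation, so a lower diastereomer ratio and a chromatographic separation are expected.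

Second, step 8 (hindered acid to isopropyl ketone). The acyl carbon sits between a quaternary centre and a silyloxy carbon, and over‑addition or ketene formation could intervene. Fallback, from 13 back to 16: reduce with LiAlH4 to [(1R,2S,7S)-7-[(tert-butyldimethylsilyl)oxy]-2-ethenyl-2,5-dimethylcyclohept-4-en-1-yl]methanol F4. Oxidise with Dess–Martin periodinane to (1S,2S,7S)-7-[(tert-butyldimethylsilyl)oxy]-2-ethenyl-2,5-dimethylcyclohept-4-ene-1-carbaldehyde F5. Add 14 at −78 °C to give 1-[(1R,2S,7S)-7-[(tert-butyldimethylsilyl)oxy]-2-ethenyl-2,5-dimethylcyclohept-4-en-1-yl]-2-methylpropan-1-ol F6 (both carbinol epimers), and oxidise again with Dess–Martin periodinane to 16.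

Third, step 10 (aldol ring closure). The lithium aldolate of a hindered ketone–ketone aldol may revert or dehydrate to the cyclopentenone. Fallback, from 17 back to 18: form the kinetic enol ether 2-methyl-1-[(1S,2R,7S)-7-[(tert-butyldimethylsilyl)oxy]-2,5-dimethyl-2-{1-[(trimethylsilyl)oxy]ethenyl}cyclohept-4-en-1-yl]propan-1-one F7 (LiN(iPr)2, Me3SiCl, −78 °C). Brominate with NBS to 1-[(1S,2R,7S)-2-(bromoacetyl)-7-[(tert-butyldimethylsilyl)oxy]-2,5-dimethylcyclohept-4-en-1-yl]-2-methylpropan-1-one F8. Close the ring by an intramolecular samarium Reformatsky reaction (SmI2, THF, −78 °C), whose samarium aldolate is far less prone to retro‑aldol or elimination, to give 18.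

**Further compounds**
F1 | step 5 | (2E)-3-methylhexa-2,5-dien-1-yl (3S)-3-[(tert-butyldimethylsilyl)oxy]-5-methylhex-5-enoate | C=CC/C(C)=C/COC(=O)C[C@@H](O[Si](C)(C)C(C)(C)C)CC(C)=C
F2 | step 5 | (Z)-trimethylsilyl ketene acetal of F1, {[(1Z,3S)-3-[(tert-butyldimethylsilyl)oxy]-5-methyl-1-{[(2E)-3-methylhexa-2,5-dien-1-yl]oxy}hexa-1,5-dien-1-yl]oxy}trimethylsilane | C=CC/C(C)=C/CO/C(O[Si](C)(C)C)=C/[C@@H](O[Si](C)(C)C(C)(C)C)CC(C)=C
F3 | step 5 | trimethylsilyl (2S,3S)-3-[(tert-butyldimethylsilyl)oxy]-5-methyl-2-[(3S)-3-methylhexa-1,5-dien-3-yl]hex-5-enoate | C[Si](C)(C)OC(=O)[C@H]([C@@H](O[Si](C)(C)C(C)(C)C)CC(C)=C)[C@](C)(C=C)CC=C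
F4 | step 8 | [(1R,2S,7S)-7-[(tert-butyldimethylsilyl)oxy]-2-ethenyl-2,5-dimethylcyclohept-4-en-1-yl]methanol | OC[C@@H]1[C@@H](O[Si](C)(C)C(C)(C)C)CC(C)=CC[C@@]1(C)C=C
F5 | step 8 | (1S,2S,7S)-7-[(tert-butyldimethylsilyl)oxy]-2-ethenyl-2,5-dimethylcyclohept-4-ene-1-carbaldehyde | O=C[C@@H]1[C@@H](O[Si](C)(C)C(C)(C)C)CC(C)=CC[C@@]1(C)C=C
F6 | step 8 | 1-[(1R,2S,7S)-7-[(tert-butyldimethylsilyl)oxy]-2-ethenyl-2,5-dimethylcyclohept-4-en-1-yl]-2-methylpropan-1-ol (both carbinol epimers) | CC(C)C(O)[C@@H]1[C@@H](O[Si](C)(C)C(C)(C)C)CC(C)=CC[C@@]1(C)C=C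
F7 | step 10 | 2-methyl-1-[(1S,2R,7S)-7-[(tert-butyldimethylsilyl)oxy]-2,5-dimethyl-2-{1-[(trimethylsilyl)oxy]ethenyl}cyclohept-4-en-1-yl]propan-1-one | CC(C)C(=O)[C@@H]1[C@@H](O[Si](C)(C)C(C)(C)C)CC(C)=CC[C@@]1(C)C(=C)O[Si](C)(C)C
F8 | step 10 | 1-[(1S,2R,7S)-2-(bromoacetyl)-7-[(tert-butyldimethylsilyl)oxy]-2,5-dimethylcyclohept-4-en-1-yl]-2-methylpropan-1-one | CC(C)C(=O)[C@@H]1[C@@H](O[Si](C)(C)C(C)(C)C)CC(C)=CC[C@@]1(C)C(=O)CBr
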